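**Retrosynthetic overview**
1. The target comes from methyl (13R)-8α,15-epoxylabdan-16-oate by ester reduction and acetylation. C13 lies α to the ester, so base can settle it on the decalin-fused oxocane.
2. The oxocane (ring C) is opened at C13–C14. In the forward direction this is a light-driven 8-endo-trig closure of a C13 α-ester radical onto an O8-vinyl ether.
3. The vinyl ether (C14, C15) comes from the tertiary C8–OH and vinyl acetate.
4. The C11–C12 bond comes from a photochemical decarboxylative Giese addition of ring-opened (+)-sclareolide to methyl 2-chloroacrylate. That reagent supplies C12, C13, C16 and the chlorine radical handle.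
5. Rings A and B, with C5, C8, C9 and C10, are bought in (+)-sclareolide. Its lactone is opened, and ring C is the only ring formed.

Assumption: labdane numbering is used for atom labels, and α/β refer to the usual terpenoid drawing (C20 and C17 methyls β, H9 α).

**Step 1**
Reactants: 1 (+)-sclareolide; 2 methyl 2-chloroacrylate
Product: 4 methyl 13-chloro-8α-hydroxy-14,15-dinorlabdan-16-oate (C13 epimers), via caesium hydroxy-carboxylate 3 (not isolated)
Conditions: CsOH·H2O (1.05 equiv), MeOH, 60 °C, evaporate; then 2 (2 equiv), 9-mesityl-3,6-di-tert-butyl-10-phenylacridinium tetrafluoroborate (2.5 mol %), MeCN/H2O 9:1, 450 nm LEDs, 25 °C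
Reagents that add atoms: methyl 2-chloroacrylate, C=C(Cl)C(=O)OC
Why: This is a photoredox decarboxylative Giese addition: the excited acridinium oxidises the carboxylate, CO2 loss gives the primary C11 radical, this adds to the CH2 end of 2, and the reduced dye turns the α-chloro radical into an enolate that water protonates; C5, C8, C9 and C10 are untouched, and C13 is left unassigned because step 3 erases it.

**Step 2**
Reactants: 4 chloro hydroxy ester; 5 vinyl acetate
Product: 6 methyl 13-chloro-8α-(ethenyloxy)-14,15-dinorlabdan-16-oate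
Conditions: [Ir(cod)Cl]2 (2 mol %), Na2CO3 (0.6 equiv), 5 (5 equiv), toluene, 100 °C; Et3N-washed silica
Reagents that add atoms: vinyl acetate, C=COC(C)=O
Why: Iridium-catalysed transfer vinylation (O–H addition to bound vinyl acetate, then loss of acetate) accepts tertiary alcohols under almost neutral conditions that spare the α-chloro ester, and the C8–O bond is never broken, so C8 is retained.

**Step 3**
Reactants: 6 chloro vinyl ether
Product: 8 methyl (13R)-8α,15-epoxylabdan-16-oate, via C13-epimeric ester mixture 7 (not isolated)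
Conditions: (TMS)3SiH (1.5 equiv), iPr3SiSH (5 mol %), Ir[dF(CF3)ppy]2(dtbbpy)PF6 (1 mol %), 2,6-lutidine (2 equiv), PhCF3, 3 mM, 450 nm LEDs, 25 °C; then NaOMe (3 equiv), MeOH, 60 °C
Reagents that add atoms: none
Why: Proposed new method: a photo-initiated silyl radical abstracts chlorine to give the electrophilic secondary α-ester radical at C13, which attacks the terminal carbon C14 of the electron-rich vinyl ether (8-endo-trig is preferred over 7-exo because it gives the α-oxy radical at C15 and avoids the O-bearing carbon), and the nucleophilic C15 radical is then quenched by the thiol, which the silane regenerates; in the boat-chair closing geometry (C12 anti to C10, C15 anti to the C8 methyl, O8 at the site that removes the transannular H/H contact) the α site of C13 points at H9, so CO2Me should take the outer β site (13R), and NaOMe should move residual 13S ester to this pseudo-equatorial epimer; the closest known reaction types are 8-endo cyclisations of α-carbonyl radicals from haloacetates onto terminal alkenes and intermolecular photoredox additions of α-halo esters to vinyl ethers, but closure onto the vinyl ether of a tertiary carbinol to make an oxocane has not been shown.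

**Step 4**
Reactants: 8 (13R)-ester
Product: 9 (13R)-8α,15-epoxylabdan-16-ol
Conditions: LiAlH4, THF, 0 °C; Fieser work-up
Reagents that add atoms: none
Why: This is a standard hydride reduction of an ester; the dialkyl ether is inert, and hydride attack outruns enolisation, so C13 is kept.

**Step 5**
Reactants: 9 primary alcohol; 10 acetic anhydride
Product: 11 (13R)-8α,15-epoxylabdan-16-yl acetate (target)
Conditions: 10 (1.5 equiv), pyridine, DMAP (5 mol %), CH2Cl2, 23 °C
Reagents that add atoms: acetic anhydride, CC(=O)OC(C)=O
Why: DMAP-catalysed acyl transfer to an unhindered primary alcohol touches no stereocentre.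

**Compound list**
1 | (+)-sclareolide | O1[C@]2(C)CC[C@H]3C(C)(C)CCC[C@]3(C)[C@H]2CC1=O | starting material
2 | methyl 2-chloroacrylate | C=C(Cl)C(=O)OC | starting material
3 | caesium 2-[(1R,2R,4aS,8aS)-2-hydroxy-2,5,5,8a-tetramethyldecahydronaphthalen-1-yl]acetate | O[C@]1(C)CC[C@H]2C(C)(C)CCC[C@]2(C)[C@H]1CC(=O)[O-].[Cs+] | intermediate
4 | methyl 2-chloro-4-[(1R,2R,4aS,8aS)-2-hydroxy-2,5,5,8a-tetramethyldecahydronaphthalen-1-yl]butanoate (C13 epimers) | O[C@]1(C)CC[C@H]2C(C)(C)CCC[C@]2(C)[C@H]1CCC(Cl)C(=O)OC | intermediate
5 | vinyl acetate | C=COC(C)=O | starting material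
6 | methyl 2-chloro-4-[(1R,2R,4aS,8aS)-2-(ethenyloxy)-2,5,5,8a-tetramethyldecahydronaphthalen-1-yl]butanoate (C13 epimers) | C=CO[C@]1(C)CC[C@H]2C(C)(C)CCC[C@]2(C)[C@H]1CCC(Cl)C(=O)OC | intermediate
7 | methyl 8α,15-epoxylabdan-16-oate, C13 epimer mixture | COC(=O)C1CCO[C@]2(C)CC[C@H]3C(C)(C)CCC[C@]3(C)[C@H]2CC1 | intermediate
8 | methyl (13R)-8α,15-epoxylabdan-16-oate | COC(=O)[C@H]1CCO[C@]2(C)CC[C@H]3C(C)(C)CCC[C@]3(C)[C@H]2CC1 | intermediate
9 | (13R)-8α,15-epoxylabdan-16-ol | OC[C@H]1CCO[C@]2(C)CC[C@H]3C(C)(C)CCC[C@]3(C)[C@H]2CC1 | intermediate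
10 | acetic anhydride | CC(=O)OC(C)=O | starting material
11 | (13R)-8α,15-epoxylabdan-16-yl acetate (CNP0152986.1) | CC(=O)OC[C@H]1CCO[C@]2(C)CC[C@H]3C(C)(C)CCC[C@]3(C)[C@H]2CC1 | target

**Step count**
Total steps: 5. Longest linear sequence: 5 (1 → 4 → 6 → 8 → 9 → 11).

**Steps most likely to fail**

*Step 3 (proposed new step).*
- Risks: the C13 radical may be reduced before the slow 8-membered closure. The vinyl ether may undergo hydrosilylation or thiol addition. The C15 radical may fragment at the O8–C8 bond.
- Fallback (ring-closing metathesis, known chemistry): it sets out from 3 and comes back to the route at 7 and then 8.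
- The C11 radical from 3 is trapped under the step 1 photocatalyst with methyl 2-[(phenylsulfonyl)methyl]acrylate. This decarboxylative radical allylation by addition–fragmentation gives the 2-methylidene hydroxy ester F1.
- The tertiary alcohol is allylated with allyl 2,2,2-trichloroacetimidate and catalytic TfOH to give the O8-allyl ether F2.
- Second-generation Grubbs catalyst, (H2IMes)(PCy3)Cl2Ru=CHPh, in toluene at 80 °C and 2 mM closes the ring to the oxocene ester F3.
- H2 over Pd/C in EtOAc gives 7, and the same NaOMe/MeOH equilibration gives 8.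

*Step 1.*
- Risks: an unactivated primary carboxylate is oxidised sluggishly. Compound 2 may polymerise or be attacked by the carboxylate.
- Fallback (alkoxy-radical fragmentation, then halogen-atom-transfer Giese addition): it sets out from 1 and comes back at 4.
- iBu2AlH in CH2Cl2 at −78 °C gives the sclareolide lactol F4.
- PhI(OAc)2 and I2 under visible light in cyclohexane cleave C11–C12 to give 11-iododriman-8α-yl formate F5.
- (TMS)3SiH under blue light with 2 gives the formate chloro ester F6.
- KHCO3 in MeOH removes the formyl group to give 4.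

*Step 2.*
- Risks: the hindered equatorial C8–OH may vinylate slowly, or may be acetylated instead.
- Fallback (acetal formation followed by elimination): it sets out from 4 and comes back at 6.
- Ethyl vinyl ether with pyridinium p-toluenesulfonate in CH2Cl2 gives the 1-ethoxyethyl ether F7.
- TMSOTf and Et3N at 0 °C silylate the less hindered ethoxy oxygen and eliminate it, leaving the vinyl ether 6.

**Further compounds**
F1 | step 3 | methyl 4-[(1R,2R,4aS,8aS)-2-hydroxy-2,5,5,8a-tetramethyldecahydronaphthalen-1-yl]-2-methylidenebutanoate | O[C@]1(C)CC[C@H]2C(C)(C)CCC[C@]2(C)[C@H]1CCC(=C)C(=O)OC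
F2 | step 3 | methyl 2-methylidene-4-[(1R,2R,4aS,8aS)-2,5,5,8a-tetramethyl-2-(prop-2-enyloxy)decahydronaphthalen-1-yl]butanoate | C=CCO[C@]1(C)CC[C@H]2C(C)(C)CCC[C@]2(C)[C@H]1CCC(=C)C(=O)OC
F3 | step 3 | methyl (13E)-8α,15-epoxylabd-13-en-16-oate | COC(=O)/C1=C/CO[C@]2(C)CC[C@H]3C(C)(C)CCC[C@]3(C)[C@H]2CC1
F4 | step 1 | 8α,12-epoxy-13,14,15,16-tetranorlabdan-12-ol (lactol, C12 epimers) | O1[C@]2(C)CC[C@H]3C(C)(C)CCC[C@]3(C)[C@H]2CC1O
F5 | step 1 | 11-iododriman-8α-yl formate | O=CO[C@]1(C)CC[C@H]2C(C)(C)CCC[C@]2(C)[C@H]1CI
F6 | step 1 | methyl 13-chloro-8α-(formyloxy)-14,15-dinorlabdan-16-oate | O=CO[C@]1(C)CC[C@H]2C(C)(C)CCC[C@]2(C)[C@H]1CCC(Cl)C(=O)OC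
F7 | step 2 | methyl 13-chloro-8α-(1-ethoxyethoxy)-14,15-dinorlabdan-16-oate | CCOC(C)O[C@]1(C)CC[C@H]2C(C)(C)CCC[C@]2(C)[C@H]1CCC(Cl)C(=O)OC
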